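## Retrosynthetic overview
1. 9 ⇒ 8: the oxirane is made last, by direct catalyst-controlled O-atom transfer to the Δ2′ olefin of the intact aryl dienyl ether (monooxygenase-like). Both stereocentres are set in this one event.
2. 8 ⇒ 4: the α-pyrone ring is made first, from a cinnamic acid by E→Z isomerisation, ortho C–H oxygenation and lactonisation. The Schenck-ene oxidation of the terminal prenyl unit runs in the same photochemical flask.
3. 4 ⇒ sinapic acid 1 + geranyl bromide 2. The symmetric 3,4,5-trioxygenated ring makes both ortho carbons equivalent, so the lactonisation has no regiochemical issue.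
4. Ring order: benzene ring bought, then pyranone (step 2), then oxirane (step 3).

Assumption: primed locants count the C10 chain from the O-bound carbon. In step 2 the events are drawn in the order of their expected rates (isomerisation, ene reaction, lactonisation), and any other order converges on 7.

## Route

Step 1
Reactants: 1 sinapic acid; 2 geranyl bromide
Product: 4 (E)-4-O-geranylsinapic acid, via geranyl 4-O-geranylsinapate 3 (not isolated)
Conditions: K2CO3 (3 equiv), 2 (2.2 equiv), DMF, Ar, rt, 14 h; then 2 M aq NaOH, THF–MeOH, 45 °C, 3 h; hexane wash of the basic layer; 1 M HCl to pH 3, 0 °C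
Reagents that add atoms: geranyl bromide (2), CC(C)=CCC/C(C)=C/CBr; sodium hydroxide, [Na+].[OH-]
Why: Williamson SN2 O-alkylation of the phenoxide and the carboxylate is followed in the same pot by BAc2 saponification, which cleaves only the allylic ester and leaves the aryl geranyl ether and all E olefins untouched; no stereocentre is involved.

Step 2
Reactants: 4 (E)-4-O-geranylsinapic acid
Product: 8 7-[(2E,5E)-7-hydroxy-3,7-dimethylocta-2,5-dienyloxy]-6,8-dimethoxycoumarin, via Z-acid 5 (not isolated), via hydroperoxy Z-acid 6 (not isolated), via coumarin hydroperoxide 7 (not isolated)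
Conditions: (−)-riboflavin (2 × 5 mol%), O2 (1 atm), MeCN–MeOH 1:1 (0.02 M), 402 nm LED, 20 °C, 24–36 h (HPLC control); Ar purge, then PPh3 (2.5 equiv), 0 °C → rt, 1 h; SiO2 separation from the isopropenyl (secondary alcohol) regioisomer
Reagents that add atoms: oxygen, O=O
Why: Proposed new method: one flavin sensitiser runs three known photochemical modes in one flask, namely triplet energy transfer (E→Z isomerisation, bringing CO2H next to the ortho C–H), 1O2 sensitisation (Schenck ene at the electron-rich Δ6′ olefin, O to C7′, H from C5′, new E-Δ5′ olefin, while Δ2′ is deactivated by the allylic aryloxy group) and SET oxidation of the Z-acid (the carboxyl O closes on the ortho carbon, which is ortho/para to the two OMe groups and identical on both sides of the ring, then H is lost and O2 reoxidises the reduced flavin), after which PPh3 reduces the O–O bond; 1O2 formation under flavin/O2 is unavoidable, so it is used productively; the product coumarin has too high a triplet energy to be sensitised; the closest known reaction types are the flavin-photocatalysed isomerisation/oxidative lactonisation of (mostly β-substituted) cinnamic acids to coumarins and the dye-sensitised Schenck ene reaction of geranyl esters and ethers; no stereocentre is formed.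

Step 3
Reactants: 8 7-[(2E,5E)-7-hydroxy-3,7-dimethylocta-2,5-dienyloxy]-6,8-dimethoxycoumarin
Product: 9 7-{[(2R,3R)-3-[(2E)-4-hydroxy-4-methylpent-2-enyl]-3-methyloxiran-2-yl]methoxy}-6,8-dimethoxycoumarin (target)
Conditions: D-fructose-derived Shi ketone (30 mol%), Oxone (1.2 equiv KHSO5) and K2CO3 added in parallel over 2 h, Bu4NHSO4 (5 mol%), MeCN–DMM 1:2 / 0.05 M Na2B4O7–Na2EDTA buffer (pH 10.5), −5 → 0 °C; stop at about 90% conversion; neutral work-up; recrystallisation or chiral HPLC to raise the ee
Reagents that add atoms: Oxone (active component potassium peroxymonosulfate), [K+].[O-]S(=O)(=O)OO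
Why: Shi asymmetric epoxidation, in which the D-fructose-derived dioxirane transfers O through the spiro transition state to the face that gives (R,R)-epoxides from E-trisubstituted olefins (the same substituent pattern as C2′/C3′ here), so syn-stereospecific transfer to the E-Δ2′ olefin sets 2′R and 3′R together; the trisubstituted Δ2′ olefin outruns the trans-disubstituted, neopentyl-like, hydroxyl-deactivated Δ5′ olefin and the electron-poor coumarin C3=C4, and the electron-rich lactone opens only slowly at 0 °C.

## Compound list
1 | sinapic acid, (E)-3-(4-hydroxy-3,5-dimethoxyphenyl)prop-2-enoic acid | COc1cc(/C=C/C(=O)O)cc(OC)c1O | starting material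
2 | geranyl bromide, (2E)-1-bromo-3,7-dimethylocta-2,6-diene | CC(C)=CCC/C(C)=C/CBr | starting material
3 | geranyl (E)-4-O-geranylsinapate | COc1cc(/C=C/C(=O)OC/C=C(\C)CCC=C(C)C)cc(OC)c1OC/C=C(\C)CCC=C(C)C | intermediate
4 | (E)-4-O-geranylsinapic acid | COc1cc(/C=C/C(=O)O)cc(OC)c1OC/C=C(\C)CCC=C(C)C | intermediate
5 | (Z)-4-O-geranylsinapic acid | COc1cc(/C=C\C(=O)O)cc(OC)c1OC/C=C(\C)CCC=C(C)C | intermediate
6 | (Z)-3-{4-[(2E,5E)-7-hydroperoxy-3,7-dimethylocta-2,5-dienyloxy]-3,5-dimethoxyphenyl}prop-2-enoic acid | COc1cc(/C=C\C(=O)O)cc(OC)c1OC/C=C(\C)C/C=C/C(C)(C)OO | intermediate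
7 | 7-[(2E,5E)-7-hydroperoxy-3,7-dimethylocta-2,5-dienyloxy]-6,8-dimethoxycoumarin | COc1cc2ccc(=O)oc2c(OC)c1OC/C=C(\C)C/C=C/C(C)(C)OO | intermediate
8 | 7-[(2E,5E)-7-hydroxy-3,7-dimethylocta-2,5-dienyloxy]-6,8-dimethoxycoumarin | COc1cc2ccc(=O)oc2c(OC)c1OC/C=C(\C)C/C=C/C(C)(C)O | intermediate
9 | 7-{[(2R,3R)-3-[(2E)-4-hydroxy-4-methylpent-2-enyl]-3-methyloxiran-2-yl]methoxy}-6,8-dimethoxycoumarin | COc1cc2ccc(=O)oc2c(OC)c1OC[C@H]1O[C@]1(C)C/C=C/C(C)(C)O | target

## Step count and risks
Total step count: 3. Longest linear sequence: 3.

**Most likely to fail: step 2.** There are four risks.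
- The acid has no β-substituent, so the Z share at the photostationary state is lower.
- The aryl geranyl ether radical cation may lose its α-H or fragment.
- Long irradiation may begin to oxidise the Δ2′ olefin.
- The ene reaction gives the tertiary and secondary hydroperoxides in about 1:1 ratio, which caps the yield.

The fallback takes the side chain out of the electron-transfer step and runs each event separately. It sets out from 1 and comes back at 7. Acetylation (Ac2O, pyridine) gives (E)-4-O-acetylsinapic acid F1. The same riboflavin/O2/402 nm conditions, now with nothing else oxidisable in the molecule, isomerise it to (Z)-4-O-acetylsinapic acid F2 and lactonise that to 7-acetoxy-6,8-dimethoxycoumarin F3. Methanolysis with catalytic K2CO3 gives isofraxidin F4. Alkylation with 2 (K2CO3, acetone, reflux) gives 7-geranyloxy-6,8-dimethoxycoumarin F5. A short separate tetraphenylporphyrin/O2/visible-light Schenck ene reaction in CH2Cl2 then delivers 7, which PPh3 reduces to 8 as in the main route.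

**Second: step 3.** There are three risks.
- Δ2′ may not be selected well enough over Δ5′.
- The ee may stay below about 90% for an allylic aryl ether.
- The lactone may partly open at pH 10.5.

The fallback moves the stereochemistry to a hydroxyl-directed epoxidation before the ether bond is made. It sets out from 1, carried to isofraxidin F4 as described above, and comes back at 9. Commercial geraniol undergoes Sharpless asymmetric epoxidation (Ti(OiPr)4, D-(−)-DIPT, TBHP, 4 Å MS, CH2Cl2, −20 °C) to (2R,3R)-2,3-epoxygeraniol F6. Mitsunobu coupling with F4 (PPh3, DIAD, THF) reacts at the primary carbon only and gives 7-[(2R,3R)-2,3-epoxygeranyloxy]-6,8-dimethoxycoumarin F7. Tetraphenylporphyrin-sensitised photooxygenation of the one remaining olefin gives the epoxy tertiary hydroperoxide F8. PPh3 reduces F8 to 9.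

**Third: step 1.** There are two risks.
- The sinapate phenoxide may be oxidised by air.
- One equivalent of 2 is spent on the ester.

The fallback builds the acrylic acid after the ether instead of alkylating the preformed acid. It sets out from 2 and comes back at 4. Commercial syringaldehyde is alkylated with 2 (K2CO3, DMF, rt) to 4-geranyloxy-3,5-dimethoxybenzaldehyde F9. Knoevenagel–Doebner condensation with malonic acid (pyridine, catalytic piperidine, 85 °C) passes through 2-(4-geranyloxy-3,5-dimethoxybenzylidene)malonic acid F10, which decarboxylates in the flask to 4.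

## Further compounds
F1 | step 2 | (E)-4-O-acetylsinapic acid | COc1cc(/C=C/C(=O)O)cc(OC)c1OC(C)=O
F2 | step 2 | (Z)-4-O-acetylsinapic acid | COc1cc(/C=C\C(=O)O)cc(OC)c1OC(C)=O
F3 | step 2 | 7-acetoxy-6,8-dimethoxycoumarin | COc1cc2ccc(=O)oc2c(OC)c1OC(C)=O
F4 | step 2 | isofraxidin, 7-hydroxy-6,8-dimethoxycoumarin | COc1cc2ccc(=O)oc2c(OC)c1O
F5 | step 2 | 7-geranyloxy-6,8-dimethoxycoumarin | COc1cc2ccc(=O)oc2c(OC)c1OC/C=C(\C)CCC=C(C)C
F6 | step 3 | (2R,3R)-2,3-epoxygeraniol | OC[C@H]1O[C@]1(C)CCC=C(C)C
F7 | step 3 | 7-[(2R,3R)-2,3-epoxygeranyloxy]-6,8-dimethoxycoumarin | COc1cc2ccc(=O)oc2c(OC)c1OC[C@H]1O[C@]1(C)CCC=C(C)C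
F8 | step 3 | 7-{[(2R,3R)-3-[(2E)-4-hydroperoxy-4-methylpent-2-enyl]-3-methyloxiran-2-yl]methoxy}-6,8-dimethoxycoumarin | COc1cc2ccc(=O)oc2c(OC)c1OC[C@H]1O[C@]1(C)C/C=C/C(C)(C)OO
F9 | step 1 | 4-geranyloxy-3,5-dimethoxybenzaldehyde | COc1cc(C=O)cc(OC)c1OC/C=C(\C)CCC=C(C)C
F10 | step 1 | 2-(4-geranyloxy-3,5-dimethoxybenzylidene)malonic acid | COc1cc(C=C(C(=O)O)C(=O)O)cc(OC)c1OC/C=C(\C)CCC=C(C)C
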